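**Retrosynthetic overview**
1. C7 side chain: cut the CH2–CH= bond; Negishi coupling of a C7 zinciomethyl core with an (E)-iodoalkene that already carries the allylic acetate (last step).
2. C2–OMe: set late by a silyl/methyl swap across the C2/C4 diketone (bulky silyl on the freer O4, methyl forced onto O2).
3. C7 endo CH2OH handle: retro-aldol opening plus reduction of an adamantane-type cage aldol (C3–C10 bond); the cage is what locks C7 endo.
4. Cage: acid-mediated closure (C1–C8, then C3–C10) of a dearomatised enal, made by amine-catalysed enantioselective alkylative dearomatisation (C5–C6) of an achiral diprenylated acylphloroglucinol with a C6 Morita–Baylis–Hillman carbonate.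
5. Ring order: the aromatic ring becomes ring A (dearomatised), ring B is annulated onto it, a third cage ring is closed and later reopened.

Numbering used for the core: C1 benzoyl bridgehead, C2 (OMe), C3 and C5 prenyl, C4 and C9 ketones, C6 CH2, C7 side chain, C8 gem-dimethyl, C10 the former aldehyde carbon. The target is (1R,5S,7S), with the C7 chain endo (on the face of the C2–C4 bridge).

Assumption: the catalyst pseudoenantiomer used, quinine-derived (DHQ)2PHAL or quinidine-derived (DHQD)2PHAL, is the one that gives the (1R,5S,7S) series drawn; nothing else changes with that choice.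

**Step 1**
Reactants: 1 (2,4,6-trihydroxyphenyl)(phenyl)methanone; 2 1-bromo-3-methylbut-2-ene (prenyl bromide)
Product: 3 [2,4,6-trihydroxy-3,5-bis(3-methylbut-2-enyl)phenyl](phenyl)methanone (clusiaphenone B)
Conditions: 2 (2.2 equiv), 10% aq. KOH, 0 °C → rt
Reagents that add atoms: none
Why: In water the phenolate oxygens are hydrogen-bonded, so the soft allylic bromide alkylates the two free ring carbons (phenolate C-alkylation, C-prenylation); no stereocentre is formed.

**Step 2**
Reactants: 4 2-bromo-3,3-diethoxyprop-1-ene; 5 acetone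
Product: 9 tert-butyl (3-formyl-2-methylbut-3-en-2-yl) carbonate, via vinyllithium 6 (not isolated), via lithium alkoxide 7 (not isolated), via acetal carbonate 8 (not isolated)
Conditions: t-BuLi (2.0 equiv), Et2O/THF, −78 °C; 5, −78 °C; Boc2O, −78 → 0 °C; H2O quench; then oxalic acid (cat.) on wet silica gel, CH2Cl2, rt
Reagents that add atoms: di-tert-butyl dicarbonate CC(C)(C)OC(=O)OC(=O)OC(C)(C)C; water O
Why: Bromine–lithium exchange gives the α-lithio acrolein acetal, which adds 1,2 to acetone; the lithium alkoxide is acylated by Boc2O and the acetal is hydrolysed by mild acid (halogen–metal exchange, carbonyl addition, O-acylation, acetal hydrolysis); no stereocentre.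

**Step 3**
Reactants: 3 clusiaphenone B; 9 tert-butyl (3-formyl-2-methylbut-3-en-2-yl) carbonate
Product: 12 cage aldol 1-benzoyl-10-hydroxy-8,8-dimethyl-3,5-bis(3-methylbut-2-enyl)adamantane-2,4,9-trione (C1/C5/C7 as in 24; 10-OH on the C6 side), via C-alkylated dienone 10 (not isolated), via endo aldehyde 11 (not isolated)
Conditions: hydroquinine or hydroquinidine 1,4-phthalazinediyl diether, (DHQ)2PHAL or (DHQD)2PHAL (10 mol%, pseudoenantiomer giving the drawn configuration), 9 (1.3 equiv), 4 Å MS, CH2Cl2/toluene 1:1, 0 °C; then solvent exchange to THF, conc. aq. HCl, 0 °C → rt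
Reagents that add atoms: none
Why: Proposed new method: tertiary-amine (Lewis-base) catalysed enantioselective alkylative dearomatisation of an acylphloroglucinol with a tertiary Morita–Baylis–Hillman carbonate, in which the quinuclidine nitrogen adds SN2′ to the CH2 terminus of 9 and expels tert-butyl carbonate (which loses CO2 to tert-butoxide and deprotonates 3), and the phenolate, held in a contact ion pair with the chiral allylammonium, displaces the amine at that CH2 through one of its two homotopic prenylated ring carbons to set C5 in 10, so the medium stays neutral, no metal phenolate gives a racemic background and the base-triggered Michael closure at the prenylated carbon (which leads to the isomeric 3-benzoyl ring system) is not started; HCl then protonates the enal and the benzoyl-bearing enol carbon captures the CMe2 terminus (C1–C8, C1 fixed by the cis ring fusion), the C7 aldehyde epimers equilibrate through the enol and only endo aldehyde 11 can close by aldol from C3 to cage 12, which locks C7 endo; the closest known reaction types are cinchona-amine-catalysed allylic alkylation with Morita–Baylis–Hillman carbonates, chiral phase-transfer alkylative dearomatisation of 3 with the corresponding acetate, and the acid-mediated closure of racemic 10 to the benzoyl-bridgehead cage.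

**Step 4**
Reactants: 12 cage aldol
Product: 14 1-benzoyl-4-hydroxy-7-(hydroxymethyl)-8,8-dimethyl-3,5-bis(3-methylbut-2-enyl)bicyclo[3.3.1]non-3-ene-2,9-dione (C1/C5/C7 as in 24; CH2OH endo), via potassium enolate 13 (not isolated)
Conditions: K2CO3 (2 equiv), THF/MeOH 1:1, 0 °C, 20 min; then NaBH4 (1.5 equiv), −40 → −20 °C; aq. NH4Cl
Reagents that add atoms: none
Why: Carbonate in methanol deprotonates the cage carbinol and retro-aldol cleavage of C3–C10 gives the stabilised C2/C4 diketonate 13, whose free endo aldehyde is then reduced by NaBH4 faster than it epimerises and faster than the enolate-masked C2/C4 or the hindered C9 and benzoyl ketones react (retro-aldol, chemoselective borohydride reduction); C7 keeps its endo configuration and the C3 and C10 centres are erased.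

**Step 5**
Reactants: 14 hydroxymethyl enol
Product: 17 1-benzoyl-7-(hydroxymethyl)-2-methoxy-8,8-dimethyl-3,5-bis(3-methylbut-2-enyl)bicyclo[3.3.1]non-2-ene-4,9-dione (C1/C5/C7 as in 24), via bis-silyl ether 15 (not isolated), via silyl ether 16 (not isolated)
Conditions: TIPSOTf (2.3 equiv), 2,6-di-tert-butyl-4-methylpyridine (3 equiv), CH2Cl2, −78 → 0 °C; Me3OBF4 (1.3 equiv), 0 °C → rt; TBAF (4 equiv), THF, 0 °C → rt
Reagents that add atoms: trimethyloxonium tetrafluoroborate C[O+](C)C.F[B-](F)(F)F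
Why: The bulky silyl triflate caps the primary alcohol and the less hindered enol oxygen O4 (O2 is eclipsed by the C1 benzoyl), the oxonium salt then methylates the only nucleophilic oxygen left, the vinylogous-ester carbonyl O2, and fluoride strips silicon from O4 and from the primary ether (silylation, Meerwein O-alkylation of a vinylogous ester, fluoride desilylation); no stereocentre changes.

**Step 6**
Reactants: 17 C2 methyl enol ether alcohol
Product: 18 1-benzoyl-7-(iodomethyl)-2-methoxy-8,8-dimethyl-3,5-bis(3-methylbut-2-enyl)bicyclo[3.3.1]non-2-ene-4,9-dione (C1/C5/C7 as in 24)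
Conditions: I2, PPh3, imidazole, CH2Cl2, 0 °C → rt, dark
Reagents that add atoms: iodine II
Why: Appel reaction: the oxyphosphonium of the primary alcohol is displaced by iodide; the enol ether, ketones and prenyl groups are inert and C7 is untouched.

**Step 7**
Reactants: 19 prop-2-yn-1-ol
Product: 21 (E)-3-iodo-2-methylprop-2-en-1-ol, via alkenylalane 20 (not isolated)
Conditions: AlMe3 (3 equiv), Cp2ZrCl2 (0.25 equiv), CH2Cl2, 0 °C → rt; I2, THF, −30 → 0 °C; aq. work-up
Reagents that add atoms: trimethylaluminium C[Al](C)C; iodine II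
Why: Zirconium-catalysed carboalumination adds methyl and aluminium syn across the alkyne with aluminium at the terminus, and iodinolysis with retention gives the (E)-iodoalkene (Negishi carboalumination).

**Step 8**
Reactants: 21 (E)-3-iodo-2-methylprop-2-en-1-ol
Product: 22 (E)-3-iodo-2-methylprop-2-en-1-yl acetate
Conditions: Ac2O, pyridine, DMAP (cat.), CH2Cl2, 0 °C → rt
Reagents that add atoms: acetic anhydride CC(=O)OC(C)=O
Why: DMAP-catalysed acetylation of the primary allylic alcohol (nucleophilic acyl substitution); the alkene geometry is not touched.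

**Step 9**
Reactants: 18 C7 iodomethyl core; 22 (E)-3-iodo-2-methylprop-2-en-1-yl acetate
Product: 24 (1R,5S,7S)-7-[(2E)-4-acetoxy-3-methylbut-2-enyl]-1-benzoyl-2-methoxy-8,8-dimethyl-3,5-bis(3-methylbut-2-enyl)bicyclo[3.3.1]non-2-ene-4,9-dione, via alkylzinc iodide 23 (not isolated)
Conditions: Zn dust (TMSCl/1,2-dibromoethane-activated), LiCl, THF, 35 °C; then 22 (1.5 equiv), PdCl2(dppf) (5 mol%), THF/NMP, rt
Reagents that add atoms: none
Why: Zinc inserts into the primary C–I bond and the alkylzinc couples with the alkenyl iodide under palladium catalysis with retention of the E geometry (Negishi coupling); oxidative addition into C–I outruns ionisation of the allylic acetate and no stereocentre is touched.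

**Compound list**
1 | (2,4,6-trihydroxyphenyl)(phenyl)methanone | O=C(c1ccccc1)c1c(O)cc(O)cc1O | starting material
2 | 1-bromo-3-methylbut-2-ene | CC(C)=CCBr | starting material
3 | [2,4,6-trihydroxy-3,5-bis(3-methylbut-2-enyl)phenyl](phenyl)methanone | O=C(c1ccccc1)c1c(O)c(CC=C(C)C)c(O)c(CC=C(C)C)c1O | intermediate
4 | 2-bromo-3,3-diethoxyprop-1-ene | C=C(Br)C(OCC)OCC | starting material
5 | acetone | CC(C)=O | starting material
6 | (3,3-diethoxyprop-1-en-2-yl)lithium | C=C([Li])C(OCC)OCC | intermediate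
7 | lithium 3-(diethoxymethyl)-2-methylbut-3-en-2-olate | C=C(C(OCC)OCC)C(C)(C)O[Li] | intermediate
8 | tert-butyl [3-(diethoxymethyl)-2-methylbut-3-en-2-yl] carbonate | C=C(C(OCC)OCC)C(C)(C)OC(=O)OC(C)(C)C | intermediate
9 | tert-butyl (3-formyl-2-methylbut-3-en-2-yl) carbonate | C=C(C=O)C(C)(C)OC(=O)OC(C)(C)C | intermediate
10 | 2-benzoyl-3,5-dihydroxy-6-(2-formyl-3-methylbut-2-enyl)-4,6-bis(3-methylbut-2-enyl)cyclohexa-2,4-dien-1-one, quaternary ring carbon configured as C5 of 24 | O=C1C(C(=O)c2ccccc2)=C(O)C(CC=C(C)C)=C(O)[C@]1(CC=C(C)C)CC(C=O)=C(C)C | intermediate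
11 | 1-benzoyl-4-hydroxy-8,8-dimethyl-3,5-bis(3-methylbut-2-enyl)-2,9-dioxobicyclo[3.3.1]non-3-ene-7-carbaldehyde, C1/C5/C7 as in 24, formyl endo | O=C1C(CC=C(C)C)=C(O)[C@]2(CC=C(C)C)C[C@H](C=O)C(C)(C)[C@@]1(C(=O)c1ccccc1)C2=O | intermediate
12 | 1-benzoyl-10-hydroxy-8,8-dimethyl-3,5-bis(3-methylbut-2-enyl)adamantane-2,4,9-trione, C1/C5/C7 as in 24, 10-OH on the C6 side (anti to the gem-dimethyl) | O=C1[C@@]3(CC=C(C)C)C(=O)[C@]2(CC=C(C)C)C[C@H]([C@@H]3O)C(C)(C)[C@@]1(C(=O)c1ccccc1)C2=O | intermediate
13 | potassium 1-benzoyl-7-formyl-8,8-dimethyl-3,5-bis(3-methylbut-2-enyl)-2,9-dioxobicyclo[3.3.1]non-3-en-4-olate, C1/C5/C7 as in 24, formyl endo | O=C1C(CC=C(C)C)=C([O-])[C@]2(CC=C(C)C)C[C@H](C=O)C(C)(C)[C@@]1(C(=O)c1ccccc1)C2=O.[K+] | intermediate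
14 | 1-benzoyl-4-hydroxy-7-(hydroxymethyl)-8,8-dimethyl-3,5-bis(3-methylbut-2-enyl)bicyclo[3.3.1]non-3-ene-2,9-dione, C1/C5/C7 as in 24, CH2OH endo | O=C1C(CC=C(C)C)=C(O)[C@]2(CC=C(C)C)C[C@H](CO)C(C)(C)[C@@]1(C(=O)c1ccccc1)C2=O | intermediate
15 | 4-O-triisopropylsilyl enol ether and 7-CH2O-triisopropylsilyl ether of 14 | O=C1C(CC=C(C)C)=C(O[Si](C(C)C)(C(C)C)C(C)C)[C@]2(CC=C(C)C)C[C@H](CO[Si](C(C)C)(C(C)C)C(C)C)C(C)(C)[C@@]1(C(=O)c1ccccc1)C2=O | intermediate
16 | 1-benzoyl-2-methoxy-8,8-dimethyl-3,5-bis(3-methylbut-2-enyl)-7-[(triisopropylsilyloxy)methyl]bicyclo[3.3.1]non-2-ene-4,9-dione, C1/C5/C7 as in 24 | COC1=C(CC=C(C)C)C(=O)[C@]2(CC=C(C)C)C[C@H](CO[Si](C(C)C)(C(C)C)C(C)C)C(C)(C)[C@@]1(C(=O)c1ccccc1)C2=O | intermediate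
17 | 1-benzoyl-7-(hydroxymethyl)-2-methoxy-8,8-dimethyl-3,5-bis(3-methylbut-2-enyl)bicyclo[3.3.1]non-2-ene-4,9-dione, C1/C5/C7 as in 24 | COC1=C(CC=C(C)C)C(=O)[C@]2(CC=C(C)C)C[C@H](CO)C(C)(C)[C@@]1(C(=O)c1ccccc1)C2=O | intermediate
18 | 1-benzoyl-7-(iodomethyl)-2-methoxy-8,8-dimethyl-3,5-bis(3-methylbut-2-enyl)bicyclo[3.3.1]non-2-ene-4,9-dione, C1/C5/C7 as in 24 | COC1=C(CC=C(C)C)C(=O)[C@]2(CC=C(C)C)C[C@H](CI)C(C)(C)[C@@]1(C(=O)c1ccccc1)C2=O | intermediate
19 | prop-2-yn-1-ol | C#CCO | starting material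
20 | dimethylaluminium (E)-3-(dimethylalumanyl)-2-methylprop-2-en-1-olate | C[Al](C)/C=C(\C)CO[Al](C)C | intermediate
21 | (E)-3-iodo-2-methylprop-2-en-1-ol | I/C=C(\C)CO | intermediate
22 | (E)-3-iodo-2-methylprop-2-en-1-yl acetate | I/C=C(\C)COC(C)=O | intermediate
23 | {[1-benzoyl-2-methoxy-8,8-dimethyl-3,5-bis(3-methylbut-2-enyl)-4,9-dioxobicyclo[3.3.1]non-2-en-7-yl]methyl}zinc iodide, C1/C5/C7 as in 24 | COC1=C(CC=C(C)C)C(=O)[C@]2(CC=C(C)C)C[C@H](C[Zn]I)C(C)(C)[C@@]1(C(=O)c1ccccc1)C2=O | intermediate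
24 | (1R,5S,7S)-7-[(2E)-4-acetoxy-3-methylbut-2-enyl]-1-benzoyl-2-methoxy-8,8-dimethyl-3,5-bis(3-methylbut-2-enyl)bicyclo[3.3.1]non-2-ene-4,9-dione | COC1=C(CC=C(C)C)C(=O)[C@]2(CC=C(C)C)C[C@H](C/C=C(\C)COC(C)=O)C(C)(C)[C@@]1(C(=O)c1ccccc1)C2=O | target

**Totals**
Total steps: 9. Longest linear sequence: 6 (steps 1, 3, 4, 5, 6, 9).

**Three steps most likely to fail**

Step 3 (the proposed new step). Risks are O- instead of C-alkylation, sequestration of the amine as its salt with the acidic phenol 3 or dienone 10, untested enantioselectivity, some amine-promoted Michael closure at the prenylated carbon before the acid is added, and acid-induced chroman formation from a prenyl group. The fallback uses known chemistry; it sets out from 7 (and uses 3 unchanged) and comes back at 12. Alkoxide 7 is quenched with acetic anhydride instead of Boc2O to give 3-(diethoxymethyl)-2-methylbut-3-en-2-yl acetate F1, which is hydrolysed as in step 2 to 3-formyl-2-methylbut-3-en-2-yl acetate F2. Compound 3 is deprotonated with LiN(SiMe3)2 (THF, 0 °C) and alkylated with F2; the chelated lithium triketonate does not cyclise, so the product is the racemic dearomatised enal, 10 together with its mirror image ent-10 F3. Conc. HCl in THF closes both, through 11 and its mirror image ent-11 F4, to the racemic cage, 12 together with its mirror image ent-12 F5. Preparative HPLC on a chiral stationary phase (amylose tris(3,5-dimethylphenylcarbamate)) then separates 12 from F5.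

Step 5. The regiochemistry rests on the silyl group choosing O4, and the oxonium salt must methylate the hindered O2 without touching the silyl ether. The fallback sets out from 14 and comes back at 17. Compound 14 is methylated directly with TMSCHN2 (i-Pr2NEt, MeOH/MeCN, 0 °C), which leaves the primary alcohol alone and gives 17 together with 1-benzoyl-7-(hydroxymethyl)-4-methoxy-8,8-dimethyl-3,5-bis(3-methylbut-2-enyl)bicyclo[3.3.1]non-3-ene-2,9-dione F6. The two are separated on silica, and F6 is demethylated with LiCl in DMSO (120 °C) back to 14 and resubmitted.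

Step 9. The C10–zinc (or C10–iodide) carbon sits directly under C3 and can close the cage, and palladium may ionise the allylic acetate. The fallback sets out from 17 and comes back at 24, and avoids any reactive C10 species other than an aldehyde. Oxidation of 17 (Dess–Martin periodinane, NaHCO3, CH2Cl2) gives the C7 endo aldehyde F7, used at once. Vinylmagnesium bromide with CeCl3 (THF, −78 °C) adds only to the aldehyde to give the vinyl carbinol F8 (either carbinol epimer serves). ClCO2Me, pyridine and DMAP give the allylic methyl carbonate F9. Pd(PPh3)4 with HCO2NH4 (THF, 50 °C) delivers hydride to the more substituted allyl terminus and gives the C7 allyl compound F10. Cross-metathesis with methacrolein (second-generation Hoveyda–Grubbs catalyst, CH2Cl2, 40 °C; the trisubstituted prenyl alkenes react far more slowly) gives the (E)-enal F11. NaBH4 with CeCl3·7H2O (MeOH, −40 °C) gives the (E)-allylic alcohol F12, and Ac2O with pyridine then gives 24.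

**Further compounds**
F1 | step 3 | 3-(diethoxymethyl)-2-methylbut-3-en-2-yl acetate | C=C(C(OCC)OCC)C(C)(C)OC(C)=O
F2 | step 3 | 3-formyl-2-methylbut-3-en-2-yl acetate | C=C(C=O)C(C)(C)OC(C)=O
F3 | step 3 | ent-10, mirror image of dienone 10, formed with 10 as the racemate | O=C1C(C(=O)c2ccccc2)=C(O)C(CC=C(C)C)=C(O)[C@@]1(CC=C(C)C)CC(C=O)=C(C)C
F4 | step 3 | ent-11, mirror image of endo aldehyde 11 | O=C1C(CC=C(C)C)=C(O)[C@@]2(CC=C(C)C)C[C@@H](C=O)C(C)(C)[C@]1(C(=O)c1ccccc1)C2=O
F5 | step 3 | ent-12, mirror image of cage aldol 12 | O=C1[C@]3(CC=C(C)C)C(=O)[C@@]2(CC=C(C)C)C[C@@H]([C@H]3O)C(C)(C)[C@]1(C(=O)c1ccccc1)C2=O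
F6 | step 5 | 1-benzoyl-7-(hydroxymethyl)-4-methoxy-8,8-dimethyl-3,5-bis(3-methylbut-2-enyl)bicyclo[3.3.1]non-3-ene-2,9-dione, C1/C5/C7 as in 24 | O=C1C(CC=C(C)C)=C(OC)[C@]2(CC=C(C)C)C[C@H](CO)C(C)(C)[C@@]1(C(=O)c1ccccc1)C2=O
F7 | step 9 | 1-benzoyl-2-methoxy-8,8-dimethyl-3,5-bis(3-methylbut-2-enyl)-4,9-dioxobicyclo[3.3.1]non-2-ene-7-carbaldehyde, C1/C5/C7 as in 24 | COC1=C(CC=C(C)C)C(=O)[C@]2(CC=C(C)C)C[C@H](C=O)C(C)(C)[C@@]1(C(=O)c1ccccc1)C2=O
F8 | step 9 | 1-benzoyl-7-(1-hydroxyprop-2-enyl)-2-methoxy-8,8-dimethyl-3,5-bis(3-methylbut-2-enyl)bicyclo[3.3.1]non-2-ene-4,9-dione, carbinol epimers | COC1=C(CC=C(C)C)C(=O)[C@]2(CC=C(C)C)C[C@H](C(O)C=C)C(C)(C)[C@@]1(C(=O)c1ccccc1)C2=O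
F9 | step 9 | methyl carbonate of F8 | COC1=C(CC=C(C)C)C(=O)[C@]2(CC=C(C)C)C[C@H](C(OC(=O)OC)C=C)C(C)(C)[C@@]1(C(=O)c1ccccc1)C2=O
F10 | step 9 | 7-allyl-1-benzoyl-2-methoxy-8,8-dimethyl-3,5-bis(3-methylbut-2-enyl)bicyclo[3.3.1]non-2-ene-4,9-dione, C1/C5/C7 as in 24 | COC1=C(CC=C(C)C)C(=O)[C@]2(CC=C(C)C)C[C@H](CC=C)C(C)(C)[C@@]1(C(=O)c1ccccc1)C2=O
F11 | step 9 | (E)-4-[1-benzoyl-2-methoxy-8,8-dimethyl-3,5-bis(3-methylbut-2-enyl)-4,9-dioxobicyclo[3.3.1]non-2-en-7-yl]-2-methylbut-2-enal | COC1=C(CC=C(C)C)C(=O)[C@]2(CC=C(C)C)C[C@H](C/C=C(\C)C=O)C(C)(C)[C@@]1(C(=O)c1ccccc1)C2=O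
F12 | step 9 | 1-benzoyl-7-[(2E)-4-hydroxy-3-methylbut-2-enyl]-2-methoxy-8,8-dimethyl-3,5-bis(3-methylbut-2-enyl)bicyclo[3.3.1]non-2-ene-4,9-dione | COC1=C(CC=C(C)C)C(=O)[C@]2(CC=C(C)C)C[C@H](C/C=C(\C)CO)C(C)(C)[C@@]1(C(=O)c1ccccc1)C2=O
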